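**Retrosynthetic overview**
1. Target 28 comes from hydrogenolysis of pentadeca-benzyl ether 27. The dioxin ring (between rings C and D) is closed by intramolecular C–O coupling in the hydroquinone made from quinone 25.
2. Ring D is dibromoquinone 23. Its two bromides are displaced in turn by the phenol of the right half (rings E–H, 21) and by the phenol of the left half (rings A–C, 12).
3. Key step: phenol 9 (from catechol) is dearomatized to bromoquinone 10. This one quinone becomes ring C (Michael arylation and cyclodehydration with phenol 6 build the furan ring) and, after HBr addition, ring D (23).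
4. Ethers A–O–B and F–O–G come from Ullmann coupling with bromoaldehyde 2, then Baeyer–Villiger oxidation to the next phenol. G–O–H comes from Ullmann coupling with iodide 19. Biaryl E–F comes from oxidative dimerization of two molecules of phenol 3 to the C2-symmetric diol 13, desymmetrized by one etherification.
5. Ring order: all eight benzene rings are bought. The furan ring (B/C) is formed in step 7 and the dioxin ring (C/D) last, in step 18.

Assumption: the SMILES has no stereodescriptor and the molecule has no stereocentre; the only possible stereogenic unit, the E–F biaryl axis, is unspecified, so the target is made as drawn (every compound that holds the E–F biaryl is racemic about that axis).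

Ring letters, in SMILES order: A = 3,5-dihydroxyphenoxy ring; B and C = the two benzo rings of the dibenzofuran (B carries A); D = outer dioxin ring; E–F = biaryl (E is on D); G and H = the two terminal ether rings.

**Route**

Step 1
Reactants: 1 3,5-bis(benzyloxy)benzaldehyde
Product: 2 3,5-bis(benzyloxy)-2-bromobenzaldehyde
Conditions: NBS, MeCN, 0 °C → rt
Reagents that add atoms: N-bromosuccinimide, O=C1CCC(=O)N1Br
Why: Electrophilic aromatic bromination goes to the carbon ortho to CHO that is ortho to one benzyloxy group and para to the other, the carbon between the two ethers being more hindered.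

Step 2
Reactants: 2 3,5-bis(benzyloxy)-2-bromobenzaldehyde; 3 3,5-bis(benzyloxy)phenol
Product: 4 3,5-bis(benzyloxy)-2-[3,5-bis(benzyloxy)phenoxy]benzaldehyde
Conditions: CuI (10 mol %), N,N-dimethylglycine·HCl (30 mol %), Cs2CO3, dioxane, 90 °C
Reagents that add atoms: none
Why: Ullmann diaryl ether synthesis, in which the ortho formyl group activates the hindered bromide and the phenol partner is unhindered.

Step 3
Reactants: 4 3,5-bis(benzyloxy)-2-[3,5-bis(benzyloxy)phenoxy]benzaldehyde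
Product: 6 3,5-bis(benzyloxy)-2-[3,5-bis(benzyloxy)phenoxy]phenol (rings A–O–B), via aryl formate 5 (not isolated)
Conditions: mCPBA, CH2Cl2, 0 °C → rt; then K2CO3 (cat.), MeOH, rt
Reagents that add atoms: mCPBA, OOC(=O)c1cccc(Cl)c1
Why: Baeyer–Villiger (Dakin-type) oxidation in which the aryl group, made electron-rich by its ortho aryloxy oxygen, migrates in preference to hydrogen, and methanolysis of the formate frees the phenol.

Step 4
Reactants: 7 catechol
Product: 8 2-(benzyloxy)phenol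
Conditions: BnBr (1.0 equiv), K2CO3, acetone, reflux
Reagents that add atoms: benzyl bromide, BrCc1ccccc1
Why: Williamson mono-etherification, with limiting benzyl bromide keeping the dibenzyl ether minor.

Step 5
Reactants: 8 2-(benzyloxy)phenol
Product: 9 2-(benzyloxy)-6-bromophenol
Conditions: NBS, i-Pr2NH (10 mol %), CH2Cl2, 0 °C
Reagents that add atoms: N-bromosuccinimide, O=C1CCC(=O)N1Br
Why: Amine-mediated ortho-selective phenol bromination, in which the N-bromoamine hydrogen-bonded to the OH delivers bromine to the only free ortho carbon rather than to the para carbon.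

Step 6
Reactants: 9 2-(benzyloxy)-6-bromophenol
Product: 10 2-(benzyloxy)-6-bromo-1,4-benzoquinone
Conditions: K2[ON(SO3)2] (Fremy's salt, 2.2 equiv), KH2PO4, acetone/H2O, rt
Reagents that add atoms: Fremy's salt (potassium nitrosodisulfonate), [K+].[K+].[O]N(S(=O)(=O)[O-])S(=O)(=O)[O-]
Why: Teuber oxidation, in which the phenoxyl radical is trapped at the free para carbon to give the p-quinone, so the aromaticity of a simple phenol is broken and its ring carbons become the electrophiles that later serve as ring C (step 7) and ring D (step 15).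

Step 7
Reactants: 6 3,5-bis(benzyloxy)-2-[3,5-bis(benzyloxy)phenoxy]phenol; 10 2-(benzyloxy)-6-bromo-1,4-benzoquinone
Product: 12 3,7,9-tris(benzyloxy)-6-[3,5-bis(benzyloxy)phenoxy]-1-bromodibenzo[b,d]furan-2-ol (rings A–B–C), via biaryl hydroquinone 11 (not isolated)
Conditions: BF3·OEt2 (20 mol %), CH2Cl2, −40 → 0 °C, 10 added slowly to 6 (1.2 equiv); then TsOH·H2O (10 mol %), toluene, 4 Å MS, 80 °C
Reagents that add atoms: none
Why: Quinone–phenol furan annulation (the arene version of the Nenitzescu 5-hydroxybenzofuran synthesis), in which the carbon ortho to the free OH of 6 adds to the quinone carbon para to the benzyloxy group (Friedel–Crafts-type Michael arylation, bromine kept under acid) and acid then dehydrates the 2,2'-dihydroxybiaryl through the protonated phloroglucinol-type ring, leaving the oxygen flanked by OBn and Br as the only free phenol.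

Step 8
Reactants: 3 3,5-bis(benzyloxy)phenol (first molecule); 3 3,5-bis(benzyloxy)phenol (second molecule)
Product: 13 4,4',6,6'-tetrakis(benzyloxy)-[1,1'-biphenyl]-2,2'-diol
Conditions: FeCl3 (10 mol %), t-BuOOt-Bu (0.5 equiv per phenol, that is 1 equiv per biaryl formed), HFIP/ClCH2CH2Cl, rt
Reagents that add atoms: none
Why: Iron-catalysed oxidative phenol homocoupling of two molecules of 3 (2 ArOH → HOAr–ArOH, the two hydrogens going to the peroxide), in which both phenols are bound to trivalent iron as phenolates so that the C–C bond forms ortho,ortho', the para carbon between two benzyloxy groups being shielded.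

Step 9
Reactants: 13 4,4',6,6'-tetrakis(benzyloxy)-[1,1'-biphenyl]-2,2'-diol; 2 3,5-bis(benzyloxy)-2-bromobenzaldehyde
Product: 14 3,5-bis(benzyloxy)-2-{[4,4',6,6'-tetrakis(benzyloxy)-2'-hydroxy-[1,1'-biphenyl]-2-yl]oxy}benzaldehyde
Conditions: 13 (3 equiv), CuI (10 mol %), N,N-dimethylglycine·HCl (30 mol %), Cs2CO3, dioxane, 90 °C; excess 13 recovered
Reagents that add atoms: none
Why: Ullmann etherification at the formyl-activated bromide, in which an excess of the C2-symmetric diol makes single arylation (desymmetrization) dominant and the second hydroxyl is more hindered once the first has reacted.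

Step 10
Reactants: 14 3,5-bis(benzyloxy)-2-{[4,4',6,6'-tetrakis(benzyloxy)-2'-hydroxy-[1,1'-biphenyl]-2-yl]oxy}benzaldehyde
Product: 15 3,5-bis(benzyloxy)-2-{[4,4',6,6'-tetrakis(benzyloxy)-2'-(methoxymethoxy)-[1,1'-biphenyl]-2-yl]oxy}benzaldehyde
Conditions: MOMCl, i-Pr2NEt, CH2Cl2, 0 → 40 °C
Reagents that add atoms: chloromethyl methyl ether, COCCl
Why: O-alkylation to the MOM acetal masks the ring E phenol, so that the phenol made in step 11 is the only one free for step 13.

Step 11
Reactants: 15 3,5-bis(benzyloxy)-2-{[4,4',6,6'-tetrakis(benzyloxy)-2'-(methoxymethoxy)-[1,1'-biphenyl]-2-yl]oxy}benzaldehyde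
Product: 17 3,5-bis(benzyloxy)-2-{[4,4',6,6'-tetrakis(benzyloxy)-2'-(methoxymethoxy)-[1,1'-biphenyl]-2-yl]oxy}phenol, via aryl formate 16 (not isolated)
Conditions: mCPBA, CH2Cl2, 0 °C → rt; then K2CO3 (cat.), MeOH, rt
Reagents that add atoms: mCPBA, OOC(=O)c1cccc(Cl)c1
Why: Baeyer–Villiger oxidation and formate methanolysis as in step 3, the ortho aryloxy group again directing aryl migration, with the MOM acetal and benzyl ethers inert.

Step 12
Reactants: 18 1,3,5-tris(benzyloxy)benzene
Product: 19 1,3,5-tris(benzyloxy)-2-iodobenzene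
Conditions: NIS (1.0 equiv), MeCN, rt
Reagents that add atoms: N-iodosuccinimide, O=C1CCC(=O)N1I
Why: Electrophilic aromatic iodination of a ring whose three free carbons are equivalent, so a single mono-iodide forms.

Step 13
Reactants: 17 3,5-bis(benzyloxy)-2-{[4,4',6,6'-tetrakis(benzyloxy)-2'-(methoxymethoxy)-[1,1'-biphenyl]-2-yl]oxy}phenol; 19 1,3,5-tris(benzyloxy)-2-iodobenzene
Product: 20 2-{4,6-bis(benzyloxy)-2-[2,4,6-tris(benzyloxy)phenoxy]phenoxy}-4,4',6,6'-tetrakis(benzyloxy)-2'-(methoxymethoxy)-1,1'-biphenyl (rings E–F–G–H, MOM on ring E)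
Conditions: CuI (20 mol %), picolinic acid (40 mol %), K3PO4, DMSO, 90 °C
Reagents that add atoms: none
Why: Ullmann diaryl ether synthesis under the picolinic acid conditions made for ortho-substituted partners, the classical way to join a phenol to a 2-halo-1,3,5-trialkoxybenzene.

Step 14
Reactants: 20 MOM-protected rings E–F–G–H
Product: 21 2'-{4,6-bis(benzyloxy)-2-[2,4,6-tris(benzyloxy)phenoxy]phenoxy}-4,4',6,6'-tetrakis(benzyloxy)-[1,1'-biphenyl]-2-ol (rings E–F–G–H, free OH on ring E)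
Conditions: HCl (conc., cat.), MeOH/THF, 45 °C
Reagents that add atoms: none
Why: Acid-catalysed acetal exchange with methanol removes the MOM group while benzyl and diaryl ethers stay, and no furan can form because the neighbouring ortho oxygen on ring F is an ether.

Step 15
Reactants: 10 2-(benzyloxy)-6-bromo-1,4-benzoquinone
Product: 23 5-(benzyloxy)-2,3-dibromo-1,4-benzoquinone, via dibromohydroquinone 22 (not isolated)
Conditions: HBr (33 % in AcOH, 1.05 equiv), CH2Cl2, −20 °C; aqueous wash; then PhI(OAc)2, CH2Cl2, rt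
Reagents that add atoms: hydrogen bromide, Br
Why: Hydrohalogenation of the quinone (conjugate addition of bromide para to the benzyloxy group, the same carbon that is attacked in step 7) followed by reoxidation of the hydroquinone.

Step 16
Reactants: 21 rings E–F–G–H phenol; 23 5-(benzyloxy)-2,3-dibromo-1,4-benzoquinone
Product: 24 2-(benzyloxy)-6-bromo-5-(aryloxy)-1,4-benzoquinone (aryloxy = 21 bound through its ring E oxygen)
Conditions: Cs2CO3, DMF, −20 °C, 23 in excess (1.3 equiv)
Reagents that add atoms: none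
Why: Addition–elimination (nucleophilic vinylic substitution) on the dibromoquinone, in which the bromide para to the benzyloxy group goes first because its carbon is beta to the carbonyl that is not tied up as a vinylogous ester, and cesium phenoxide in DMF favours attack through oxygen rather than carbon.

Step 17
Reactants: 24 ring D bromoquinone carrying rings E–H; 12 rings A–B–C dibenzofuranol
Product: 25 2-(benzyloxy)-5-(aryloxy from 21)-6-(aryloxy from 12)-1,4-benzoquinone
Conditions: Cs2CO3, DMF, 0 °C → rt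
Reagents that add atoms: none
Why: Second addition–elimination at the remaining C–Br, in which the phenoxide of 12 has both ortho positions blocked and so reacts only at oxygen, low temperature limiting exchange of the aryloxy group already present.

Step 18
Reactants: 25 bis(aryloxy)quinone
Product: 27 pentadeca-O-benzyl ether of the target (all hydroxyls benzylated except the ring D hydroxyl next to the carbon that carries the O–ring E ether), via hydroquinone 26 (not isolated)
Conditions: Na2S2O4, THF/H2O, rt; then CuI (20 mol %), N,N-dimethylglycine·HCl (60 mol %), Cs2CO3, degassed dioxane, 100 °C, 5 mM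
Reagents that add atoms: none
Why: Dithionite reduction to the hydroquinone and intramolecular Ullmann etherification, in which only the hydroxyl ortho to the ring C ether can reach the C–Br of ring C (six-membered dioxin ring) while the other hydroxyl stays free as the target requires.

Step 19
Reactants: 27 pentadeca-O-benzyl ether of the target
Product: 28 target CNP0192765.0
Conditions: H2 (1 atm), Pd(OH)2/C, THF/MeOH, rt, work-up under argon
Reagents that add atoms: none
Why: Hydrogenolysis of the fifteen benzyl ethers under neutral conditions, which spares the diaryl ethers, the dibenzofuran and the dioxin and avoids acid that could dehydrate the E–F biaryl diol to a second furan.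

**Compound list**
1 | 3,5-bis(benzyloxy)benzaldehyde | O=Cc1cc(OCc2ccccc2)cc(OCc2ccccc2)c1 | starting material
2 | 3,5-bis(benzyloxy)-2-bromobenzaldehyde | O=Cc1cc(OCc2ccccc2)cc(OCc2ccccc2)c1Br | intermediate
3 | 3,5-bis(benzyloxy)phenol | Oc1cc(OCc2ccccc2)cc(OCc2ccccc2)c1 | starting material
4 | 3,5-bis(benzyloxy)-2-[3,5-bis(benzyloxy)phenoxy]benzaldehyde | O=Cc1cc(OCc2ccccc2)cc(OCc2ccccc2)c1Oc1cc(OCc2ccccc2)cc(OCc2ccccc2)c1 | intermediate
5 | 3,5-bis(benzyloxy)-2-[3,5-bis(benzyloxy)phenoxy]phenyl formate | O=COc1cc(OCc2ccccc2)cc(OCc2ccccc2)c1Oc1cc(OCc2ccccc2)cc(OCc2ccccc2)c1 | intermediate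
6 | 3,5-bis(benzyloxy)-2-[3,5-bis(benzyloxy)phenoxy]phenol | Oc1cc(OCc2ccccc2)cc(OCc2ccccc2)c1Oc1cc(OCc2ccccc2)cc(OCc2ccccc2)c1 | intermediate
7 | catechol | Oc1ccccc1O | starting material
8 | 2-(benzyloxy)phenol | Oc1ccccc1OCc1ccccc1 | intermediate
9 | 2-(benzyloxy)-6-bromophenol | Oc1c(Br)cccc1OCc1ccccc1 | intermediate
10 | 2-(benzyloxy)-6-bromocyclohexa-2,5-diene-1,4-dione | O=C1C=C(OCc2ccccc2)C(=O)C(Br)=C1 | intermediate
11 | 5-(benzyloxy)-3-bromo-2-{4,6-bis(benzyloxy)-3-[3,5-bis(benzyloxy)phenoxy]-2-hydroxyphenyl}benzene-1,4-diol | Oc1cc(OCc2ccccc2)c(O)c(Br)c1-c1c(OCc2ccccc2)cc(OCc2ccccc2)c(Oc2cc(OCc3ccccc3)cc(OCc3ccccc3)c2)c1O | intermediate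
12 | 3,7,9-tris(benzyloxy)-6-[3,5-bis(benzyloxy)phenoxy]-1-bromodibenzo[b,d]furan-2-ol | Oc1c(Br)c2c(cc1OCc1ccccc1)oc1c(Oc3cc(OCc4ccccc4)cc(OCc4ccccc4)c3)c(OCc3ccccc3)cc(OCc3ccccc3)c12 | intermediate
13 | 4,4',6,6'-tetrakis(benzyloxy)-[1,1'-biphenyl]-2,2'-diol | Oc1cc(OCc2ccccc2)cc(OCc2ccccc2)c1-c1c(O)cc(OCc2ccccc2)cc1OCc1ccccc1 | intermediate
14 | 3,5-bis(benzyloxy)-2-{[4,4',6,6'-tetrakis(benzyloxy)-2'-hydroxy-[1,1'-biphenyl]-2-yl]oxy}benzaldehyde | O=Cc1cc(OCc2ccccc2)cc(OCc2ccccc2)c1Oc1cc(OCc2ccccc2)cc(OCc2ccccc2)c1-c1c(O)cc(OCc2ccccc2)cc1OCc1ccccc1 | intermediate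
15 | 3,5-bis(benzyloxy)-2-{[4,4',6,6'-tetrakis(benzyloxy)-2'-(methoxymethoxy)-[1,1'-biphenyl]-2-yl]oxy}benzaldehyde | O=Cc1cc(OCc2ccccc2)cc(OCc2ccccc2)c1Oc1cc(OCc2ccccc2)cc(OCc2ccccc2)c1-c1c(OCOC)cc(OCc2ccccc2)cc1OCc1ccccc1 | intermediate
16 | 3,5-bis(benzyloxy)-2-{[4,4',6,6'-tetrakis(benzyloxy)-2'-(methoxymethoxy)-[1,1'-biphenyl]-2-yl]oxy}phenyl formate | O=COc1cc(OCc2ccccc2)cc(OCc2ccccc2)c1Oc1cc(OCc2ccccc2)cc(OCc2ccccc2)c1-c1c(OCOC)cc(OCc2ccccc2)cc1OCc1ccccc1 | intermediate
17 | 3,5-bis(benzyloxy)-2-{[4,4',6,6'-tetrakis(benzyloxy)-2'-(methoxymethoxy)-[1,1'-biphenyl]-2-yl]oxy}phenol | Oc1cc(OCc2ccccc2)cc(OCc2ccccc2)c1Oc1cc(OCc2ccccc2)cc(OCc2ccccc2)c1-c1c(OCOC)cc(OCc2ccccc2)cc1OCc1ccccc1 | intermediate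
18 | 1,3,5-tris(benzyloxy)benzene | C(Oc1cc(OCc2ccccc2)cc(OCc2ccccc2)c1)c1ccccc1 | starting material
19 | 1,3,5-tris(benzyloxy)-2-iodobenzene | Ic1c(OCc2ccccc2)cc(OCc2ccccc2)cc1OCc1ccccc1 | intermediate
20 | 2-{4,6-bis(benzyloxy)-2-[2,4,6-tris(benzyloxy)phenoxy]phenoxy}-4,4',6,6'-tetrakis(benzyloxy)-2'-(methoxymethoxy)-1,1'-biphenyl | C(Oc1cc(OCc2ccccc2)cc(OCc2ccccc2)c1Oc1cc(OCc2ccccc2)cc(OCc2ccccc2)c1Oc1cc(OCc2ccccc2)cc(OCc2ccccc2)c1-c1c(OCOC)cc(OCc2ccccc2)cc1OCc1ccccc1)c1ccccc1 | intermediate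
21 | 2'-{4,6-bis(benzyloxy)-2-[2,4,6-tris(benzyloxy)phenoxy]phenoxy}-4,4',6,6'-tetrakis(benzyloxy)-[1,1'-biphenyl]-2-ol | C(Oc1cc(OCc2ccccc2)cc(OCc2ccccc2)c1Oc1cc(OCc2ccccc2)cc(OCc2ccccc2)c1Oc1cc(OCc2ccccc2)cc(OCc2ccccc2)c1-c1c(O)cc(OCc2ccccc2)cc1OCc1ccccc1)c1ccccc1 | intermediate
22 | 2-(benzyloxy)-5,6-dibromobenzene-1,4-diol | Oc1c(OCc2ccccc2)cc(O)c(Br)c1Br | intermediate
23 | 5-(benzyloxy)-2,3-dibromocyclohexa-2,5-diene-1,4-dione | O=C1C(OCc2ccccc2)=CC(=O)C(Br)=C1Br | intermediate
24 | 2-(benzyloxy)-6-bromo-5-(aryloxy)-1,4-benzoquinone, aryloxy = 21 bound through its ring E oxygen | O=C1C(OCc2ccccc2)=CC(=O)C(Oc2cc(OCc3ccccc3)cc(OCc3ccccc3)c2-c2c(OCc3ccccc3)cc(OCc3ccccc3)cc2Oc2c(OCc3ccccc3)cc(OCc3ccccc3)cc2Oc2c(OCc3ccccc3)cc(OCc3ccccc3)cc2OCc2ccccc2)=C1Br | intermediate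
25 | 2-(benzyloxy)-1,4-benzoquinone carrying at C5 the aryloxy group of 21 and at C6 the aryloxy group of 12 (bound through the dibenzofuran C2 oxygen) | O=C1C(OCc2ccccc2)=CC(=O)C(Oc2cc(OCc3ccccc3)cc(OCc3ccccc3)c2-c2c(OCc3ccccc3)cc(OCc3ccccc3)cc2Oc2c(OCc3ccccc3)cc(OCc3ccccc3)cc2Oc2c(OCc3ccccc3)cc(OCc3ccccc3)cc2OCc2ccccc2)=C1Oc1c(Br)c2c(cc1OCc1ccccc1)oc1c(Oc3cc(OCc4ccccc4)cc(OCc4ccccc4)c3)c(OCc3ccccc3)cc(OCc3ccccc3)c12 | intermediate
26 | hydroquinone (benzene-1,4-diol) corresponding to 25 | Oc1c(OCc2ccccc2)cc(O)c(Oc2cc(OCc3ccccc3)cc(OCc3ccccc3)c2-c2c(OCc3ccccc3)cc(OCc3ccccc3)cc2Oc2c(OCc3ccccc3)cc(OCc3ccccc3)cc2Oc2c(OCc3ccccc3)cc(OCc3ccccc3)cc2OCc2ccccc2)c1Oc1c(Br)c2c(cc1OCc1ccccc1)oc1c(Oc3cc(OCc4ccccc4)cc(OCc4ccccc4)c3)c(OCc3ccccc3)cc(OCc3ccccc3)c12 | intermediate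
27 | pentadeca-O-benzyl ether of 28, free OH only on ring D next to the carbon bearing the O–ring E ether | c1ccccc1COc1cc(OCc2ccccc2)cc(Oc2c(OCc3ccccc3)cc(OCc3ccccc3)c3c2oc2cc(OCc4ccccc4)c4c(c23)Oc2c(OCc3ccccc3)cc(O)c(Oc3cc(OCc5ccccc5)cc(OCc5ccccc5)c3-c3c(OCc5ccccc5)cc(OCc5ccccc5)cc3Oc3c(OCc5ccccc5)cc(OCc5ccccc5)cc3Oc3c(OCc5ccccc5)cc(OCc5ccccc5)cc3OCc3ccccc3)c2O4)c1 | intermediate
28 | CNP0192765.0 | Oc1cc(O)cc(Oc2c(O)cc(O)c3c2oc2cc(O)c4c(c23)Oc2c(O)cc(O)c(Oc3cc(O)cc(O)c3-c3c(O)cc(O)cc3Oc3c(O)cc(O)cc3Oc3c(O)cc(O)cc3O)c2O4)c1 | target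

**Step count and risks**

Total: 19 steps. Longest linear sequence: 10 steps (3 → 13 → 14 → 15 → 17 → 20 → 21 → 24 → 25 → 27 → 28).

Step 7 is the most likely to fail. The risks are attack para rather than ortho to the OH of 6, oxidation of 11 by 10, and loss of benzyl groups under acid. The fallback sets out from 10 (with 6) and comes back at 12. Quinone 10 is treated with HC(OMe)3 and TsOH (cat.) in MeOH, which ketalizes the unhindered carbonyl and gives the monoketal 2-(benzyloxy)-6-bromo-4,4-dimethoxycyclohexa-2,5-dien-1-one F1. F1 and 6 with TfOH (cat.) in CH2Cl2/HFIP at −20 °C exchange one methoxy group for the phenol oxygen. The tethered ortho carbon then closes a five-membered ring onto the enone carbon next to C–Br, and loss of two MeOH gives 12. Because the C–O bond is made first, para attack is impossible and no phenol–phenol dehydration is needed.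

Step 8 is the second risk. The dimerization may give ortho,para' or para,para' isomers, and FeCl3 may cleave benzyl ethers. The fallback sets out from 3 and comes back at 13. Two molecules of 3 are tied together with i-Pr2SiCl2 and imidazole in DMF to give bis[3,5-bis(benzyloxy)phenoxy]di(propan-2-yl)silane F2. PhI(OCOCF3)2 with BF3·OEt2 in CH2Cl2 at −40 °C couples the two rings within the tether to give the seven-membered cyclic silyl ether 1,3,9,11-tetrakis(benzyloxy)-6,6-di(propan-2-yl)dibenzo[d,f][1,3,2]dioxasilepine F3, which can only arise from ortho,ortho' coupling. K2CO3 (cat.) in MeOH then releases 13.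

Step 17 is the third risk. The hindered phenoxide of 12 must displace the last bromide next to the bulky ring E ether, and exchange of that aryloxy group would scramble the two halves. The fallback sets out from 23 (with 12 and 21) and comes back at 25; it inverts the order of attachment with a sulfur placeholder. Thiophenol and Et3N in CH2Cl2 at −40 °C displace the bromide para to the benzyloxy group of 23 and give 2-(benzyloxy)-6-bromo-5-(phenylsulfanyl)-1,4-benzoquinone F4. The phenoxide of 12 (Cs2CO3, DMF) then displaces the remaining bromide, next to a small substituent and with no exchangeable aryloxy group present, to give the 6-(dibenzofuranyloxy)-5-(phenylsulfanyl)quinone F5. mCPBA (2.2 equiv) oxidizes the sulfide to the 5-(phenylsulfonyl)quinone F6. Phenol 21 with Cs2CO3 displaces the sulfinate, a far better leaving group than aryloxide, and gives 25.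

**Further compounds**
F1 | step 7 | 2-(benzyloxy)-6-bromo-4,4-dimethoxycyclohexa-2,5-dien-1-one | O=C1C(OCc2ccccc2)=CC(OC)(OC)C=C1Br
F2 | step 8 | bis[3,5-bis(benzyloxy)phenoxy]di(propan-2-yl)silane | CC(C)[Si](Oc1cc(OCc2ccccc2)cc(OCc2ccccc2)c1)(Oc1cc(OCc2ccccc2)cc(OCc2ccccc2)c1)C(C)C
F3 | step 8 | 1,3,9,11-tetrakis(benzyloxy)-6,6-di(propan-2-yl)dibenzo[d,f][1,3,2]dioxasilepine | CC(C)[Si]1(Oc2cc(OCc3ccccc3)cc(OCc3ccccc3)c2-c2c(O1)cc(OCc3ccccc3)cc2OCc2ccccc2)C(C)C
F4 | step 17 | 2-(benzyloxy)-6-bromo-5-(phenylsulfanyl)cyclohexa-2,5-diene-1,4-dione | O=C1C(OCc2ccccc2)=CC(=O)C(Sc2ccccc2)=C1Br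
F5 | step 17 | 2-(benzyloxy)-5-(phenylsulfanyl)-1,4-benzoquinone carrying at C6 the aryloxy group of 12 | O=C1C(OCc2ccccc2)=CC(=O)C(Sc2ccccc2)=C1Oc1c(Br)c2c(cc1OCc1ccccc1)oc1c(Oc3cc(OCc4ccccc4)cc(OCc4ccccc4)c3)c(OCc3ccccc3)cc(OCc3ccccc3)c12
F6 | step 17 | 2-(benzyloxy)-5-(phenylsulfonyl)-1,4-benzoquinone carrying at C6 the aryloxy group of 12 | O=C1C(OCc2ccccc2)=CC(=O)C(S(=O)(=O)c2ccccc2)=C1Oc1c(Br)c2c(cc1OCc1ccccc1)oc1c(Oc3cc(OCc4ccccc4)cc(OCc4ccccc4)c3)c(OCc3ccccc3)cc(OCc3ccccc3)c12
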